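The ratio we carry is target gained per minute, and the maple run gives it: 6.6% of the electrophile charged at 3.00 min makes 0.0220 /min. We call this the warm slope: the share of the charged electrophile that becomes target in a minute at 50 °C, with electrophile and free base fully charged (an initial rate).

| flask | electrophile | free base | protonated nucleophile | protic impurity | temperature | remark | time |
|---|---|---|---|---|---|---|---|
| elm | 0.40 M | 0.44 M | 0.52 M | 0.12 M | 35 °C | run made earlier |  |
| maple | 0.40 M | 0.44 M | 0.52 M | 0.17 M | 50 °C | run made earlier |  |
| oak | 0.40 M | 0.44 M | 0.52 M | 0.26 M | 35 °C | run made earlier |  |
| ash | 0.40 M | 0.88 M | 0.52 M | 0.12 M | 50 °C | run made earlier |  |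
| south | 0.40 M | 0.440 M (fed, over 4.0 min) | 0.520 M | 0.120 M |  | the addition at 20 °C, then warmed to 50 °C; the feed brings no volume worth counting | 6.0 min |
| north-east | 0.40 M | 0.440 M (fed, over 4.0 min) | 0.520 M | 0.120 M | 50 °C | all else is in the flask from the start; the feed brings no volume worth counting | 6.0 min |
| west | 0.40 M | 0.440 M | 0.520 M | 0.120 M | 50 °C | everything together at the start | 6.0 min |
| south-east | 0.40 M (fed, over 4.0 min) | 0.440 M | 0.520 M | 0.120 M | 50 °C | all else is in the flask from the start; the feed brings no volume worth counting | 6.0 min |

- elm (time / min: target / %): 2.00: 1.1; 4.00: 1.5; 5.00: 2.1; 8.00: 3.6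
- maple (time / min: target / %): 0.500: 1.3; 1.33: 2.9; 3.00: 6.6; 8.00: 14.9
- oak (time / min: target / %): 4.00: 1.8; 8.00: 3.2; 10.0: 3.7; 15.0: 5.5
- ash (time / min: target / %): 2.00: 5.9; 4.00: 12.2; 5.00: 15.1; 8.00: 22.7

(scatter of a reading: 0.3 percentage points)

- the flask with the highest amount of target, in percent of the electrophile charged ("all alike" if they lie within 1.5 percentage points) (south / north-east / west / south-east / all alike)
- final target, as a percentage of the electrophile charged, in south
- final target, as a percentage of the electrophile charged, in north-east
- final target, as a percentage of the electrophile charged, in west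
- final target, as a percentage of the electrophile charged, in south-east

- steps that have been proposed: acid set free + free base <-> salt of the base; acid set free + target -> side product; nucleophile + acid set free <-> protonated nucleophile; nucleophile + protic impurity -> quenched reagent; electrophile + nucleophile -> acid set free + target

The maple curve starts straight, since 2.9% at 1.33 min gives 0.0218 /min too. Then it has a knee: from 3.00 min to 8.00 min its slope is 0.0166 /min, less, and no level shows by its last reading of 14.9%. West has less protic impurity than maple, but ash, with 0.12 M of it like west, bends as well: its slope is 0.0305 /min up to 4.00 min and then 0.0263 /min up to 8.00 min, less. So a straight line to 6.0 min is a first estimate that leans high, and we use it as that.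

Ash has twice the free base of maple and less protic impurity, and its slope is 1.39 times the warm slope, near the root of two, 1.41. We therefore count a steady feed of free base as 0.667 of its time, the mean of that root, and a steady feed of electrophile as half of its time. Elm's slope of 0.00450 /min is lower at 35 °C, and 20 °C is colder still, so in our reckoning we leave south's cold feed out. Our reckoning, warm slope times warm minutes:

west: 13.2%

north-east: 10.3%

south-east: 8.80%

south: 4.40%

The forecast, which holds that the “target rate tracks free nucleophile”, names west as we do, with 4.8% for south, 9.5% for north-east, 12.2% for west and 8.3% for south-east, lower than ours in west and higher in south.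

The flasks give 4.94% in south, 10.6% in north-east, 13.0% in west and 10.2% in south-east, so west holds the most target.

    acid set free + free base ⇌ salt of the base (K = 29000 /M, k = 0.0510 /M/s, Ea = 73.0 kJ/mol, ΔH = −27.0 kJ/mol)
    acid set free + target → side product (k = 0.0130 /M/s, Ea = 51.0 kJ/mol)
    nucleophile + acid set free ⇌ protonated nucleophile, settled at all times (K = 490 /M, ΔH = −84.0 kJ/mol)
    nucleophile + protic impurity → quenched reagent (k = 0.0430 /M/s, Ea = 73.0 kJ/mol)
    electrophile + nucleophile → acid set free + target (k = 0.0120 /M/s, Ea = 52.0 kJ/mol)
    (constants at 50 °C)

The warm slope misses west by 0.20 percentage points and south by 0.54 points, but south-east stands 1.4 points above its line. In west at 2.50 min, nucleophile goes to target 1.1 times as fast as it goes to quenched reagent, so about half of what these two steps use at that moment becomes target. At 6.00 min west holds 0.0520 M of target beside 0.0495 M of quenched reagent.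

The earlier runs and the new flask stem from a simulated flask for an exercise, noise included.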